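**Retrosynthetic overview** (carotenoid numbering: ring C1–C6, chain C7–C15 then C15'–C10')
1. Target 24 ⇐ ring expansion of the vinyl oxirane in (9Z)-5,6-epoxide 23: the oxirane oxygen moves from C6 to C8, giving the 2,5-dihydrofuran last and setting C8.
2. 23 ⇐ Suzuki union at C8–C9 of ring vinyl iodide 11 (C1–C8) with the cis-alkenylboronate 22 (C9–C10'), which fixes 9Z.
3. 22 ⇐ cis-diborylpropene 21 (C9, C10, C19; from propyne) + pentaenyl iodide 19. 19 ⇐ enynol 12 (C11–C15), CHI3 (C15'), enynol 15 (C10'–C14') and Me3Al (C20').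
4. 11 ⇐ Takai iodo-olefination (C8) of epoxy aldehyde 10 ⇐ Sharpless epoxidation of allylic alcohol 8 ⇐ CBS-reduced annulation product of mesityl oxide and methyl acetoacetate.
5. Ring order: cyclohexene (step 1), oxirane (step 5), dihydrofuran by ring expansion (step 15).

Assumption: the target is taken exactly as drawn, i.e. (3S,5R,8S) with C8 cis to C11 across C9=C10 (9Z) and all other chain double bonds E; compounds 12, 15 and 20 are taken as commercial.

**Step 1**
Reactants: 1 mesityl oxide (4-methylpent-3-en-2-one); 2 methyl acetoacetate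
Product: 5 methyl (1RS)-2,6,6-trimethyl-4-oxocyclohex-2-ene-1-carboxylate, via Michael adduct 3 (not isolated), via aldol 4 (not isolated)
Conditions: ZnCl2 (0.2 equiv), toluene/heptane, reflux, Dean–Stark
Reagents that add atoms: none
Why: Michael addition of the acetoacetate CH to the β-carbon of mesityl oxide followed by intramolecular aldol condensation (Robinson-type annulation, the classical isophorone-carboxylate synthesis) builds the ring with C7 in place; the ester-bearing centre is racemic and is erased in step 3.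

**Step 2**
Reactants: 5 methyl (1RS)-2,6,6-trimethyl-4-oxocyclohex-2-ene-1-carboxylate
Product: 6 methyl (1RS,4S)-4-hydroxy-2,6,6-trimethylcyclohex-2-ene-1-carboxylate (both C1 epimers)
Conditions: (R)-Me-CBS (10 mol %), catecholborane (1.5 equiv), toluene, −78 °C
Reagents that add atoms: none
Why: Corey–Bakshi–Shibata reduction, in which the (R)-oxazaborolidine treats the alkenyl arm as the large group and delivers hydride to give the 4S carbinol (C3 of the target) regardless of the remote racemic centre.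

**Step 3**
Reactants: 6 methyl (1RS,4S)-4-hydroxy-2,6,6-trimethylcyclohex-2-ene-1-carboxylate
Product: 7 methyl (4R)-4-hydroxy-2,6,6-trimethylcyclohex-1-ene-1-carboxylate
Conditions: NaOMe (0.3 equiv), MeOH, 50 °C
Reagents that add atoms: none
Why: Base-mediated 1,3-prototropic shift through the ester dienolate moves the alkene to the tetrasubstituted, ester-conjugated position (thermodynamic control), merges both epimers and leaves the carbinol untouched (its descriptor becomes R only because the ranking of its neighbours changes).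

**Step 4**
Reactants: 7 methyl (4R)-4-hydroxy-2,6,6-trimethylcyclohex-1-ene-1-carboxylate
Product: 8 (1R)-4-(hydroxymethyl)-3,5,5-trimethylcyclohex-3-en-1-ol
Conditions: DIBAL-H (4 equiv), CH2Cl2, −78 °C → 0 °C; Rochelle salt
Reagents that add atoms: none
Why: Hydride reduction of the hindered conjugated ester (excess reagent covers the free hydroxyl) gives the primary allylic alcohol needed to direct the epoxidation.

**Step 5**
Reactants: 8 (1R)-4-(hydroxymethyl)-3,5,5-trimethylcyclohex-3-en-1-ol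
Product: 9 [(1R,4S,6R)-4-hydroxy-2,2,6-trimethyl-7-oxabicyclo[4.1.0]heptan-1-yl]methanol
Conditions: Ti(OiPr)4 (20 mol %), D-(−)-DET (24 mol %), t-BuOOH, 4 Å MS, CH2Cl2, −20 °C
Reagents that add atoms: tert-butyl hydroperoxide, CC(C)(C)OO
Why: Sharpless asymmetric epoxidation, in which the D-(−)-tartrate titanium complex delivers oxygen through the primary allylic alkoxide to the alkene face anti to the ring hydroxyl, setting 5R,6R under reagent control.

**Step 6**
Reactants: 9 [(1R,4S,6R)-4-hydroxy-2,2,6-trimethyl-7-oxabicyclo[4.1.0]heptan-1-yl]methanol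
Product: 10 (1S,4S,6R)-4-hydroxy-2,2,6-trimethyl-7-oxabicyclo[4.1.0]heptane-1-carbaldehyde
Conditions: TEMPO (10 mol %), PhI(OAc)2 (1.1 equiv), CH2Cl2, 0 °C → rt
Reagents that add atoms: none
Why: Oxoammonium (TEMPO/PhI(OAc)2) oxidation is selective for the primary over the secondary alcohol, and the resulting aldehyde is non-enolisable so the epoxide centres are safe.

**Step 7**
Reactants: 10 (1S,4S,6R)-4-hydroxy-2,2,6-trimethyl-7-oxabicyclo[4.1.0]heptane-1-carbaldehyde
Product: 11 (1R,3S,6S)-6-[(E)-2-iodoethenyl]-1,5,5-trimethyl-7-oxabicyclo[4.1.0]heptan-3-ol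
Conditions: CrCl2 (6 equiv), CHI3 (2 equiv), THF/dioxane, 0 °C → rt
Reagents that add atoms: iodoform, IC(I)I
Why: Takai iodo-olefination adds C8 as an (E)-vinyl iodide (high E selectivity with the α-quaternary aldehyde) and tolerates the epoxide and the free hydroxyl.

**Step 8**
Reactants: 12 (E)-3-methylpent-2-en-4-yn-1-ol
Product: 13 (E)-3-methylpent-2-en-4-ynal
Conditions: MnO2 (10 equiv), CH2Cl2, rt
Reagents that add atoms: none
Why: MnO2 oxidises the allylic alcohol to the enynal without touching the alkyne or the E geometry (C13=C14 of the target).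

**Step 9**
Reactants: 13 (E)-3-methylpent-2-en-4-ynal
Product: 14 (1E,3E)-1-iodo-4-methylhexa-1,3-dien-5-yne
Conditions: CrCl2 (6 equiv), CHI3 (2 equiv), THF/dioxane, 0 °C, dark
Reagents that add atoms: iodoform, IC(I)I
Why: Takai iodo-olefination of the enal gives the (E)-alkenyl iodide (C15=C15') and leaves the terminal alkyne untouched.

**Step 10**
Reactants: 15 (E)-pent-2-en-4-yn-1-ol; 14 (1E,3E)-1-iodo-4-methylhexa-1,3-dien-5-yne
Product: 17 (2E,4E,6E,8E)-4,9-dimethylundeca-2,4,6,8-tetraen-10-yn-1-ol, via alkenylalane 16 (not isolated)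
Conditions: Me3Al (3 equiv), Cp2ZrCl2 (0.2 equiv), (CH2Cl)2, rt; evaporate; then 14, ZnCl2 (1 equiv), Pd(PPh3)4 (5 mol %), THF, rt
Reagents that add atoms: trimethylaluminium, C[Al](C)C
Why: Negishi zirconium-catalysed methylalumination (syn, methyl to the internal alkyne carbon, fixing C13'=C14' as E) followed by palladium/zinc alkenyl–alkenyl cross-coupling with retention on both partners; excess Me3Al is stripped before coupling so the terminal alkyne of 14 survives.

**Step 11**
Reactants: 17 (2E,4E,6E,8E)-4,9-dimethylundeca-2,4,6,8-tetraen-10-yn-1-ol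
Product: 19 (2E,4E,6E,8E,10E)-11-iodo-4,9-dimethylundeca-2,4,6,8,10-pentaen-1-ol, via alkenylzirconocene 18 (not isolated)
Conditions: Cp2Zr(H)Cl (2.3 equiv), THF, rt, dark; then I2, 0 °C
Reagents that add atoms: iodine, II
Why: Hydrozirconation adds syn with zirconium at the terminal carbon and iodinolysis proceeds with retention, giving the (E)-alkenyl iodide (C11=C12); the extra equivalent covers the hydroxyl.

**Step 12**
Reactants: 20 propyne
Product: 21 2,2'-[(E)-prop-1-ene-1,2-diyl]bis(4,4,5,5-tetramethyl-1,3,2-dioxaborolane), the two boryl groups cis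
Conditions: B2pin2 (1 equiv), Pt(PPh3)4 (3 mol %), DMF, 80 °C, sealed tube
Reagents that add atoms: bis(pinacolato)diboron, CC1(C)OB(OC1(C)C)B1OC(C)(C)C(C)(C)O1
Why: Platinum-catalysed syn-diboration of the alkyne (Miyaura) places both boron atoms on the same side, which is the source of the 9Z geometry.

**Step 13**
Reactants: 19 (2E,4E,6E,8E,10E)-11-iodo-4,9-dimethylundeca-2,4,6,8,10-pentaen-1-ol; 21 cis-1,2-diborylpropene
Product: 22 (2E,4E,6E,8E,10E,12E)-4,9-dimethyl-13-(4,4,5,5-tetramethyl-1,3,2-dioxaborolan-2-yl)tetradeca-2,4,6,8,10,12-hexaen-1-ol (boron cis to C11; 12E only because carbon outranks boron)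
Conditions: 21 (1.2 equiv), Pd(PPh3)4 (5 mol %), TlOEt, THF/H2O, rt, dark
Reagents that add atoms: none
Why: Suzuki–Miyaura coupling occurs selectively at the less hindered terminal C–B bond with retention, forming C10–C11 and leaving the internal boronate cis to the new chain.

**Step 14**
Reactants: 11 (1R,3S,6S)-6-[(E)-2-iodoethenyl]-1,5,5-trimethyl-7-oxabicyclo[4.1.0]heptan-3-ol; 22 chain boronate
Product: 23 (1R,3S,6S)-6-[(1E,3Z,5E,7E,9E,11E,13E)-15-hydroxy-3,7,12-trimethylpentadeca-1,3,5,7,9,11,13-heptaen-1-yl]-1,5,5-trimethyl-7-oxabicyclo[4.1.0]heptan-3-ol, i.e. (3S,5R,6S,9Z)-5,6-epoxy-5,6-dihydro-10'-apo-β-carotene-3,10'-diol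
Conditions: Pd(PPh3)4 (10 mol %), TlOEt (1.5 equiv), degassed THF/H2O, rt, dark
Reagents that add atoms: none
Why: Suzuki–Miyaura coupling of the hindered alkenylboronate with the alkenyl iodide proceeds with retention on both partners (7E, 9Z), and the basic thallium conditions spare the acid-labile vinyl epoxide.

**Step 15**
Reactants: 23 (3S,5R,6S,9Z)-5,6-epoxy-5,6-dihydro-10'-apo-β-carotene-3,10'-diol
Product: 24 (2S,6S,7aR)-2-[(2Z,4E,6E,8E,10E,12E)-14-hydroxy-6,11-dimethyltetradeca-2,4,6,8,10,12-hexaen-2-yl]-4,4,7a-trimethyl-2,4,5,6,7,7a-hexahydro-1-benzofuran-6-ol (target)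
Conditions: TRIP chiral phosphoric acid (5 mol %, one antipode), 4 Å MS, toluene, −40 °C, dark
Reagents that add atoms: none
Why: Proposed new method: a catalyst-controlled version of the carotenoid epoxide–furanoid rearrangement, in which the chiral phosphoric acid protonates the oxirane, the C6–O bond ionises to a polyene-delocalised cation held as a contact ion pair by the chiral phosphate (which also hydrogen-bonds the C5 hydroxyl), and the C5 oxygen closes onto one face of C8 to give the 2,5-dihydrofuran (oxirane-to-dihydrofuran ring expansion) with 8S, while C5 keeps its bond and configuration and the short-lived ion pair keeps 9Z; the closest known reactions are the unselective Brønsted-acid rearrangement of 5,6-epoxy carotenoids to 8R/8S furanoid mixtures and chiral-phosphate ion-pair control of epoxide openings and allyl-cation captures; the catalyst antipode that gives 8S is fixed by running both once.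

**Compound list**
1 | mesityl oxide | CC(=O)C=C(C)C | starting material
2 | methyl acetoacetate | CC(=O)CC(=O)OC | starting material
3 | methyl 2-acetyl-3,3-dimethyl-5-oxohexanoate (Michael adduct) | COC(=O)C(C(C)=O)C(C)(C)CC(C)=O | intermediate
4 | methyl 2-hydroxy-2,6,6-trimethyl-4-oxocyclohexane-1-carboxylate (aldol) | COC(=O)C1C(C)(O)CC(=O)CC1(C)C | intermediate
5 | methyl (1RS)-2,6,6-trimethyl-4-oxocyclohex-2-ene-1-carboxylate | COC(=O)C1C(C)=CC(=O)CC1(C)C | intermediate
6 | methyl (1RS,4S)-4-hydroxy-2,6,6-trimethylcyclohex-2-ene-1-carboxylate | COC(=O)C1C(C)=C[C@@H](O)CC1(C)C | intermediate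
7 | methyl (4R)-4-hydroxy-2,6,6-trimethylcyclohex-1-ene-1-carboxylate | COC(=O)C1=C(C)C[C@@H](O)CC1(C)C | intermediate
8 | (1R)-4-(hydroxymethyl)-3,5,5-trimethylcyclohex-3-en-1-ol | OCC1=C(C)C[C@@H](O)CC1(C)C | intermediate
9 | [(1R,4S,6R)-4-hydroxy-2,2,6-trimethyl-7-oxabicyclo[4.1.0]heptan-1-yl]methanol | OC[C@@]12O[C@]1(C)C[C@@H](O)CC2(C)C | intermediate
10 | (1S,4S,6R)-4-hydroxy-2,2,6-trimethyl-7-oxabicyclo[4.1.0]heptane-1-carbaldehyde | O=C[C@@]12O[C@]1(C)C[C@@H](O)CC2(C)C | intermediate
11 | (1R,3S,6S)-6-[(E)-2-iodoethenyl]-1,5,5-trimethyl-7-oxabicyclo[4.1.0]heptan-3-ol | I/C=C/[C@@]12O[C@]1(C)C[C@@H](O)CC2(C)C | intermediate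
12 | (E)-3-methylpent-2-en-4-yn-1-ol | C#C/C(C)=C/CO | starting material
13 | (E)-3-methylpent-2-en-4-ynal | C#C/C(C)=C/C=O | intermediate
14 | (1E,3E)-1-iodo-4-methylhexa-1,3-dien-5-yne | C#C/C(C)=C/C=C/I | intermediate
15 | (E)-pent-2-en-4-yn-1-ol | C#C/C=C/CO | starting material
16 | [(1E,3E)-5-(dimethylalumanyloxy)-2-methylpenta-1,3-dien-1-yl]dimethylalumane (alkenylalane) | C[Al](C)/C=C(C)/C=C/CO[Al](C)C | intermediate
17 | (2E,4E,6E,8E)-4,9-dimethylundeca-2,4,6,8-tetraen-10-yn-1-ol | C#C/C(C)=C/C=C/C=C(C)/C=C/CO | intermediate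
18 | C11 alkenylzirconocene chloride of 17, hydroxyl carried as its zirconocene alkoxide (Cp drawn σ-bonded) | Cl[Zr](C1C=CC=C1)(C1C=CC=C1)/C=C/C(C)=C/C=C/C=C(C)/C=C/CO[Zr](Cl)(C1C=CC=C1)C1C=CC=C1 | intermediate
19 | (2E,4E,6E,8E,10E)-11-iodo-4,9-dimethylundeca-2,4,6,8,10-pentaen-1-ol | I/C=C/C(C)=C/C=C/C=C(C)/C=C/CO | intermediate
20 | propyne | CC#C | starting material
21 | 2,2'-[(E)-prop-1-ene-1,2-diyl]bis(4,4,5,5-tetramethyl-1,3,2-dioxaborolane), boryl groups cis | C/C(B1OC(C)(C)C(C)(C)O1)=C/B1OC(C)(C)C(C)(C)O1 | intermediate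
22 | (2E,4E,6E,8E,10E,12E)-4,9-dimethyl-13-(4,4,5,5-tetramethyl-1,3,2-dioxaborolan-2-yl)tetradeca-2,4,6,8,10,12-hexaen-1-ol | C/C(B1OC(C)(C)C(C)(C)O1)=C/C=C/C(C)=C/C=C/C=C(C)/C=C/CO | intermediate
23 | (3S,5R,6S,9Z)-5,6-epoxy-5,6-dihydro-10'-apo-β-carotene-3,10'-diol | C/C(=C/C=C/C(C)=C/C=C/C=C(C)/C=C/CO)/C=C/[C@@]12O[C@]1(C)C[C@@H](O)CC2(C)C | intermediate
24 | (2S,6S,7aR)-2-[(2Z,4E,6E,8E,10E,12E)-14-hydroxy-6,11-dimethyltetradeca-2,4,6,8,10,12-hexaen-2-yl]-4,4,7a-trimethyl-2,4,5,6,7,7a-hexahydro-1-benzofuran-6-ol | C/C(=C/C=C/C(C)=C/C=C/C=C(C)/C=C/CO)[C@@H]1C=C2C(C)(C)C[C@H](O)C[C@@]2(C)O1 | target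

**Totals**
Total step count: 15. Longest linear sequence: 9 steps (1–7, 14, 15); the chain branch is 7 steps (8–11, 13, 14, 15) and step 12 is a one-step side branch.

**Three steps most likely to fail**

Step 15 (the new catalyst-controlled ring expansion) may give poor C8 selectivity or erode 9Z. The fallback uses known chemistry and sets out from 23: the classical acid-catalysed epoxide–furanoid rearrangement (about 0.005 M HCl in CHCl3, 0 °C, minutes) gives 24 together with its C8 epimer, (2R,6S,7aR)-2-[(2Z,4E,6E,8E,10E,12E)-14-hydroxy-6,11-dimethyltetradeca-2,4,6,8,10,12-hexaen-2-yl]-4,4,7a-trimethyl-2,4,5,6,7,7a-hexahydro-1-benzofuran-6-ol F8. The epimers are separated by preparative HPLC and F8 is re-equilibrated with the same acid and recycled, so the route comes back at 24 by separation instead of catalyst control.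

Step 3 (conjugative isomerisation) may stop at an unfavourable α/β equilibrium because the hindered ester is twisted out of conjugation. The fallback sets out from 5 and replaces steps 2 and 3:
- isopropenyl acetate/TsOH converts 5 into the dienol acetate methyl 4-acetoxy-2,6,6-trimethylcyclohexa-1,3-diene-1-carboxylate F1;
- NaBH4 in EtOH/H2O (the enol-acetate/borohydride deconjugation known from steroid enones) gives racemic methyl (4RS)-4-hydroxy-2,6,6-trimethylcyclohex-1-ene-1-carboxylate F2;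
- lipase PS with vinyl acetate acylates the R alcohol to methyl (4R)-4-acetoxy-2,6,6-trimethylcyclohex-1-ene-1-carboxylate F3, which is separated from the unreacted S alcohol;
- K2CO3/MeOH returns the route to 7.

Step 6 (primary-selective oxidation) may fail because the neopentylic primary alcohol is hindered while the secondary ring alcohol is not. The fallback sets out from 7 and uses a protecting-group strategy:
- TBSCl/imidazole gives methyl (4R)-4-{[tert-butyl(dimethyl)silyl]oxy}-2,6,6-trimethylcyclohex-1-ene-1-carboxylate F4;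
- DIBAL-H gives [(4R)-4-{[tert-butyl(dimethyl)silyl]oxy}-2,6,6-trimethylcyclohex-1-en-1-yl]methanol F5;
- the same Sharpless epoxidation gives [(1R,4S,6R)-4-{[tert-butyl(dimethyl)silyl]oxy}-2,2,6-trimethyl-7-oxabicyclo[4.1.0]heptan-1-yl]methanol F6;
- Dess–Martin periodinane gives (1S,4S,6R)-4-{[tert-butyl(dimethyl)silyl]oxy}-2,2,6-trimethyl-7-oxabicyclo[4.1.0]heptane-1-carbaldehyde F7;
- buffered TBAF removes the silyl group and returns the route to 10.

**Further compounds**
F1 | step 3 | methyl 4-acetoxy-2,6,6-trimethylcyclohexa-1,3-diene-1-carboxylate | COC(=O)C1=C(C)C=C(OC(C)=O)CC1(C)C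
F2 | step 3 | methyl (4RS)-4-hydroxy-2,6,6-trimethylcyclohex-1-ene-1-carboxylate | COC(=O)C1=C(C)CC(O)CC1(C)C
F3 | step 3 | methyl (4R)-4-acetoxy-2,6,6-trimethylcyclohex-1-ene-1-carboxylate | COC(=O)C1=C(C)C[C@@H](OC(C)=O)CC1(C)C
F4 | step 6 | methyl (4R)-4-{[tert-butyl(dimethyl)silyl]oxy}-2,6,6-trimethylcyclohex-1-ene-1-carboxylate | COC(=O)C1=C(C)C[C@@H](O[Si](C)(C)C(C)(C)C)CC1(C)C
F5 | step 6 | [(4R)-4-{[tert-butyl(dimethyl)silyl]oxy}-2,6,6-trimethylcyclohex-1-en-1-yl]methanol | OCC1=C(C)C[C@@H](O[Si](C)(C)C(C)(C)C)CC1(C)C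
F6 | step 6 | [(1R,4S,6R)-4-{[tert-butyl(dimethyl)silyl]oxy}-2,2,6-trimethyl-7-oxabicyclo[4.1.0]heptan-1-yl]methanol | OC[C@@]12O[C@]1(C)C[C@@H](O[Si](C)(C)C(C)(C)C)CC2(C)C
F7 | step 6 | (1S,4S,6R)-4-{[tert-butyl(dimethyl)silyl]oxy}-2,2,6-trimethyl-7-oxabicyclo[4.1.0]heptane-1-carbaldehyde | O=C[C@@]12O[C@]1(C)C[C@@H](O[Si](C)(C)C(C)(C)C)CC2(C)C
F8 | step 15 | (2R,6S,7aR)-2-[(2Z,4E,6E,8E,10E,12E)-14-hydroxy-6,11-dimethyltetradeca-2,4,6,8,10,12-hexaen-2-yl]-4,4,7a-trimethyl-2,4,5,6,7,7a-hexahydro-1-benzofuran-6-ol | C/C(=C/C=C/C(C)=C/C=C/C=C(C)/C=C/CO)[C@H]1C=C2C(C)(C)C[C@H](O)C[C@@]2(C)O1
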